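The vessel starts with substrate and initiator, and partner runs in until the volume stands at twice the start.

substrate 0.058 M; partner 2.50 equiv (fed, over 25 min); initiator 0.64 mol%; time 8.0 h; the fed solution adds 1.0 times the starting volume

- why nothing more happens at 8.0 h, or that something still does (it is still moving / the partner has run out first / all of the substrate has reacted)
- how much of the substrate has reacted by 8.0 h
- how much product there is at 8.0 h, in percent of the substrate charged

- percent here means substrate units held: one ended chains counts as two
- two of one species on the left: rate k times its square, two consumed each time
- amounts are per litre of the starting volume; all of the dose is in the solution fed
- the reaction counts as stopped when no species that holds the substrate changes by six tenths of a point or more over the second half of the time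
- run time (flask): 8.0 h

    initiator → 2 initiating radical (k1 = 0.0056 /min)
    partner + first chain carrier → product + second chain carrier (k2 = 2.2 × 10⁵ /M/min)
    substrate + initiating radical → capped initiator + first chain carrier (k3 = 2.5 × 10⁵ /M/s)
    first chain carrier → ended carrier (k4 = 210 /min)
    2 first chain carrier → ended chains (k5 = 4 × 10⁸ /M/s)
    substrate + second chain carrier → by-product + first chain carrier (k6 = 36000 /M/s)

The bench rule says a radical-started run is over after 4 half-lives of its initiator. Here k1 = 0.0056 /min gives a half-life of 2.06 h, so the run holds 3.88 half-lives and leaves 6.80% of the initiator. By the rule the run is close to over.

But the rule counts one event per radical, and each initiator gives two first chain carriers, which cycle. Once fed, and before any is used, c(partner) is 0.0725 M, so the first chain carrier meets partner at a pseudo-first-order 16000 /min and ends by itself at 210 /min. This ratio, the kinetic chain length, is 76.0, and it marks the border: with a chain this long, a small remnant of initiator still counts.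

We call the tail the conversion still to come at a given time: twice the initiator left, as a share of the substrate charged, times the chain length. At 8.0 h the tail is 6.61%. It ignores carriers ending in pairs and partner used up, so it sits on the high side. The stopping mark looks at the second half of the run, and over that half the tail shrinks by 19 percentage points. Because that is over one point, well past the stopping mark, we commit to "still moving". Our reckoning gives no figure for conversion or product.

The forecast says: it is still moving, with 49% reacted and 47.5% product, since the first chain carrier “keeps the partner-limited chain going at a slowly fading rate”.

The flask gives: it is still moving, with 48.8% reacted and 47.6% product, close to the forecast's figures. From 4.00 h to 8.00 h the largest share moved by 12 points. Left until 80.0 h, the substrate goes from 51.2% to 46.2%, a further 5 points against our tail of 6.61%.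

Read at 30 h, the same flask has a tail of 0.00407%, under one point, so we expect the substrate to stand still from there on. It shows 53.8% reacted and 52.5% product, with substrate at 46.2%, the same as the 46.2% at 80.0 h.

The rate constants were set for the occasion, and the outcome is calculated.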